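**Plan**

1. Retrosynthetic cuts: (i) rings A and B together, at the two bonds to the ring-A carbinol carbon (as C=O) and at the A/B fusion bond (allene–alkyne–CO closure, after adding H2 back to rings A and C); (ii) the bond from ring C's quaternary C(CH3) to the ring-B CH(OH) carbon ([2,3]-Wittig); (iii) the ring-C enone C=C (aldol); (iv) the two bonds joining ring D's CH2CH2C(CH3)2CH2 chain to the two C/D fusion carbons.
2. Enabling feature: in ring D the C(CH3)2 carbon is 1,3 to both C/D fusion carbons, so of the two ring-D CH2 groups bonded to them one is neopentyl. 1,4-Diiodo-2,2-dimethylbutane is therefore an electrophile only at its other end (bond to the quaternary C–CH3 fusion carbon, an amide α-carbon) and, after iodine–lithium exchange, a nucleophile at the neopentyl end (bond to the fusion CH, the amide carbonyl carbon).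
3. Forward order: acyclic keto acid → valinol bicyclic lactam (temporary ring) → ring D by one-pot alkylation/cycloacylation with loss of the template → ring C by aldol → trans fusion by Li/NH3 → carbonyl transposition and [2,3]-Wittig → allene → rings A and B in one Pauson–Khand step → two reductions.
4. Stereochemistry: the lactam template sets the quaternary C/D carbon; Li/NH3 sets the fusion CH and the equatorial side chain; Luche reduction plus suprafacial [2,3]-shift relays this to the second quaternary carbon; both carbinol centres come from catalyst control; the last two CH centres come from hydroxyl-directed hydrogenation.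

Key step: step 5

Remark: compounds 1, 2, 5 and 8 are taken as commercial; the (S)-valinol template is chosen on the assumption that the lactam enolate is alkylated anti to its angular chain (the (R)-template would be used if the sense proves opposite).

**Step 1**
Reactants: 1 5-bromo-2-methylpent-1-ene; 2 glutaric anhydride
Product: 4 9-methyl-5-oxodec-9-enoic acid, via Grignard reagent 3 (not isolated)
Conditions: Mg, THF, 40 °C; added to 2, THF, −78 → 0 °C; 1 M HCl
Reagents that add atoms: none
Why: Grignard acylation of a cyclic anhydride at low temperature should stop at the δ-keto acid because the magnesium carboxylate formed is unreactive.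

**Step 2**
Reactants: 4 9-methyl-5-oxodec-9-enoic acid; 5 (S)-valinol
Product: 6 (3S,8aR)-8a-(4-methylpent-4-en-1-yl)-3-(propan-2-yl)hexahydro-5H-[1,3]oxazolo[3,2-a]pyridin-5-one
Conditions: toluene, reflux, Dean–Stark
Reagents that add atoms: none
Why: Meyers lactam formation under water removal should give the thermodynamically preferred cis-fused N,O-acetal in which the isopropyl group and the angular chain share the convex face, so the valinol centre sets the aminal centre.

**Step 3**
Reactants: 6 bicyclic lactam
Product: 7 6-methyl derivative of lactam 6 (both C6 epimers)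
Conditions: LiN(i-Pr)2, THF, −78 °C; MeI, −78 → −20 °C
Reagents that add atoms: iodomethane, CI
Why: Lactam enolate alkylation installs the methyl group; the new centre is re-enolized in step 5, so its configuration does not matter.

**Step 4**
Reactants: 8 2,2-dimethylbutane-1,4-diol
Product: 9 1,4-diiodo-2,2-dimethylbutane
Conditions: PPh3, I2, imidazole, toluene, 90 °C
Reagents that add atoms: iodine, II
Why: Appel-type iodination should convert both primary alcohols, the neopentyl one needing the elevated temperature.

**Step 5**
Reactants: 7 6-methyl lactam; 9 1,4-diiodo-2,2-dimethylbutane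
Product: 12 (S)-2,5,5-trimethyl-2-(7-methyl-3-oxooct-7-en-1-yl)cyclohexan-1-one, via iodoalkyl lactam 10 (not isolated), via tricyclic hemiaminal 11 (not isolated)
Conditions: s-BuLi, THF, −78 °C; 9, −78 → −20 °C; t-BuLi (2.2 equiv), −78 → 0 °C; 1 M HCl, THF, rt
Reagents that add atoms: water, O
Why: Proposed new method: s-BuLi (leaving no amine N–H in the flask) regenerates the lactam enolate, which is alkylated only at the unhindered CH2–I of 9 because the other C–I is neopentyl; t-BuLi then exchanges that neopentyl iodide faster than it can add to the hindered α-quaternary lactam carbonyl, the primary alkyllithium adds intramolecularly to that carbonyl, and acid hydrolysis of the hemiaminal and of the N,O-acetal releases 12 and valinol. The closest known reaction types are the sequential alkylation of Meyers bicyclic lactams followed by intermolecular organolithium addition to the lactam carbonyl, and the Parham-type anionic cyclization of iodoalkyl amides. Ring D closes in a 6-exo-trig addition to the lactam C=O, after the intermolecular alkylation has made its first ring bond. The quaternary methyl-bearing centre is set in the alkylation by the bicyclic template, the second electrophile entering the enolate anti to the angular chain, which with the (S)-valinol template should give the (S) centre; the carbonyl carbon that takes the second bond is not stereogenic. The step needs selectivity between the two C–I bonds, secured by the C(CH3)2 carbon that makes one of them neopentyl, and between exchange and carbonyl addition, secured by low temperature and the shielding of the lactam carbonyl.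

**Step 6**
Reactants: 12 diketone
Product: 13 (4aS)-4a,7,7-trimethyl-1-(3-methylbut-3-en-1-yl)-4,4a,5,6,7,8-hexahydronaphthalen-2(3H)-one
Conditions: KOH, EtOH, 60 °C
Reagents that add atoms: none
Why: Intramolecular aldol condensation (second stage of a Robinson annulation) should give the six-membered conjugated enone as the thermodynamic product, forming ring C without a new stereocentre.

**Step 7**
Reactants: 13 bicyclic enone
Product: 14 (1S,4aS,8aS)-4a,7,7-trimethyl-1-(3-methylbut-3-en-1-yl)octahydronaphthalen-2(1H)-one
Conditions: Li, NH3(l), THF, t-BuOH (1 equiv), −78 °C; NH4Cl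
Reagents that add atoms: none
Why: Dissolving-metal (Birch-type) enone reduction should protonate the β-carbon axially, anti to the angular methyl, giving the trans ring fusion, and axial protonation of the enolate (or later equilibration) places the side chain equatorial.

**Step 8**
Reactants: 14 trans-decalone
Product: 15 (1S,4aS,8aS)-4a,7,7-trimethyl-1-(3-methylbut-3-en-1-yl)-4a,5,6,7,8,8a-hexahydronaphthalen-2(1H)-one
Conditions: LiN(i-Pr)2, THF, −78 °C; N-tert-butylbenzenesulfinimidoyl chloride, −78 °C
Reagents that add atoms: none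
Why: Mukaiyama dehydrogenation: the kinetic enolate forms at the unsubstituted α-CH2 and is converted in one pot into the enone by sulfur transfer and elimination.

**Step 9**
Reactants: 15 enone
Product: 16 (1S,4aS,8aS)-2,4a,7,7-tetramethyl-1-(3-methylbut-3-en-1-yl)-1,2,4a,5,6,7,8,8a-octahydronaphthalen-2-ol (carbinol epimers)
Conditions: MeLi, CeCl3, THF, −78 °C
Reagents that add atoms: methyllithium, [Li]C
Why: Cerium-assisted 1,2-addition of methyllithium to the enone carbonyl suppresses enolization; the carbinol configuration is lost in step 10.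

**Step 10**
Reactants: 16 tertiary allylic alcohol
Product: 17 (4S,4aS,8aR)-3,6,6,8a-tetramethyl-4-(3-methylbut-3-en-1-yl)-4a,5,6,7,8,8a-hexahydronaphthalen-1(4H)-one
Conditions: pyridinium chlorochromate (C5H5NH)[CrO3Cl], 4 Å molecular sieves, CH2Cl2, rt
Reagents that add atoms: none
Why: Babler–Dauben oxidative 1,3-transposition: the chromate ester of the tertiary allylic alcohol undergoes a [3,3] shift and oxidation to the β-methyl enone.

**Step 11**
Reactants: 17 transposed enone
Product: 18 (1R,4S,4aS,8aR)-3,6,6,8a-tetramethyl-4-(3-methylbut-3-en-1-yl)-1,4,4a,5,6,7,8,8a-octahydronaphthalen-1-ol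
Conditions: NaBH4, CeCl3·7H2O, MeOH, −78 → 0 °C
Reagents that add atoms: none
Why: Luche 1,2-reduction: hydride should attack axially from the face opposite the adjacent angular methyl, giving the equatorial alcohol cis to that methyl.

**Step 12**
Reactants: 18 allylic alcohol
Product: 19 but-2-yn-1-yl ether of 18
Conditions: NaH, 1-bromobut-2-yne, Bu4NI (cat.), THF/DMF, 0 °C → rt
Reagents that add atoms: 1-bromobut-2-yne, CC#CCBr
Why: Williamson etherification of the alkoxide with a reactive propargylic bromide.

**Step 13**
Reactants: 19 allyl propargyl ether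
Product: 20 1-[(1S,2S,4aS,8aS)-2,4a,7,7-tetramethyl-1-(3-methylbut-3-en-1-yl)-1,2,4a,5,6,7,8,8a-octahydronaphthalen-2-yl]but-2-yn-1-ol (carbinol epimers)
Conditions: n-BuLi, THF, −78 → −20 °C; NH4Cl
Reagents that add atoms: none
Why: [2,3]-Wittig rearrangement: the propargylic carbanion adds suprafacially, so the new C–C bond at the second quaternary carbon forms on the face that carried the ether oxygen (cis to the angular methyl) while the alkene shifts; the carbinol centre is corrected in steps 14 and 15.

**Step 14**
Reactants: 20 propargylic alcohol mixture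
Product: 21 1-[(1S,2S,4aS,8aS)-2,4a,7,7-tetramethyl-1-(3-methylbut-3-en-1-yl)-1,2,4a,5,6,7,8,8a-octahydronaphthalen-2-yl]but-2-yn-1-one
Conditions: Dess–Martin periodinane, NaHCO3, CH2Cl2, 0 °C → rt
Reagents that add atoms: none
Why: Dess–Martin oxidation to the ynone erases the uncontrolled carbinol centre.

**Step 15**
Reactants: 21 ynone
Product: 22 (1S)-propargylic alcohol corresponding to 20
Conditions: RuCl[(S,S)-TsDPEN](p-cymene) (cat.), HCO2H/Et3N (5:2), CH2Cl2, rt
Reagents that add atoms: none
Why: Noyori asymmetric transfer hydrogenation: the alkynyl group takes the place of the aryl group in the usual model, so the (S,S) catalyst should give the (S) carbinol under catalyst control.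

**Step 16**
Reactants: 22 (S)-propargylic alcohol
Product: 23 tert-butyldimethylsilyl ether of 22
Conditions: TBSOTf, 2,6-lutidine, CH2Cl2, −78 → 0 °C
Reagents that add atoms: tert-butyldimethylsilyl trifluoromethanesulfonate, CC(C)(C)[Si](C)(C)OS(=O)(=O)C(F)(F)F
Why: Silylation with the silyl triflate protects the hindered alcohol against the carbene and organolithium reagents of steps 17 and 18.

**Step 17**
Reactants: 23 silyl ether
Product: 24 gem-dibromocyclopropane from the side-chain alkene of 23 (cyclopropane epimers)
Conditions: CHBr3, KOt-Bu, pentane, −10 → 0 °C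
Reagents that add atoms: bromoform, BrC(Br)Br
Why: Dibromocarbene addition (first stage of the Doering–LaFlamme allene synthesis) should occur at the unhindered 1,1-disubstituted alkene rather than at the ring alkene flanked by two quaternary carbons or at the internal alkyne.

**Step 18**
Reactants: 24 gem-dibromocyclopropane
Product: 25 allene with the side chain CH2CH2C(CH3)=C=CH2
Conditions: MeLi, Et2O, −78 → −30 °C
Reagents that add atoms: none
Why: Doering–LaFlamme (Skattebøl) rearrangement: bromine–lithium exchange gives a cyclopropylidene carbenoid that opens to the 1,1-disubstituted allene.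

**Step 19**
Reactants: 25 allenyne
Product: 26 tetracyclic dienone (ring-A cyclopentenone, ring-B tetrasubstituted alkene, silyl ether, ring-C alkene)
Conditions: [RhCl(CO)2]2 (cat.), CO (1 atm), toluene, 90 °C
Reagents that add atoms: carbon monoxide, [C-]#[O+]
Why: Rhodium-catalysed allenic Pauson–Khand reaction: monovalent rhodium should couple the alkyne, the distal allene double bond and CO, closing ring A and the eight-membered ring B at once and leaving the proximal allene bond as the tetrasubstituted ring-B alkene; no stereocentre is formed.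

**Step 20**
Reactants: 26 dienone
Product: 27 ring-A (R)-allylic alcohol of 26
Conditions: (S)-2-methyl-CBS-oxazaborolidine (cat.), catecholborane, toluene, −78 °C
Reagents that add atoms: none
Why: Corey–Bakshi–Shibata reduction of the α-methyl cyclopentenone under catalyst control, the alkenyl side acting as the large group, should give the (R) carbinol with the (S) catalyst.

**Step 21**
Reactants: 27 silyl ether alcohol
Product: 28 dienediol
Conditions: Bu4NF, THF, rt; NH4Cl
Reagents that add atoms: none
Why: Fluoride desilylation frees the second directing hydroxyl.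

**Step 22**
Reactants: 28 dienediol
Product: 29 target diol CNP0213887.1
Conditions: H2 (1 atm), [Ir(cod)(PCy3)(py)]PF6 (cat.), CH2Cl2, 0 °C → rt
Reagents that add atoms: none
Why: Hydroxyl-directed hydrogenation with Crabtree's catalyst: both allylic hydroxyls lie on the same face of ring A and should deliver H2 to that face of the tetrasubstituted ring-A alkene, setting the two adjacent CH centres (methyl trans to the ring-A hydroxyl), while the disubstituted ring-C alkene is also saturated and the tetrasubstituted ring-B alkene, lacking an allylic hydroxyl, should remain.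

**Compound list**

1 | 5-bromo-2-methylpent-1-ene | C=C(C)CCCBr | starting material
2 | glutaric anhydride | O=C1CCCC(=O)O1 | starting material
3 | (4-methylpent-4-en-1-yl)magnesium bromide | C=C(C)CCC[Mg]Br | intermediate
4 | 9-methyl-5-oxodec-9-enoic acid | OC(=O)CCCC(=O)CCCC(C)=C | intermediate
5 | (S)-valinol | CC(C)[C@H](N)CO | starting material
6 | (3S,8aR)-8a-(4-methylpent-4-en-1-yl)-3-(propan-2-yl)hexahydro-5H-[1,3]oxazolo[3,2-a]pyridin-5-one | O=C1CCC[C@@]2(CCCC(C)=C)OC[C@H](C(C)C)N12 | intermediate
7 | 6-methyl derivative of 6 (C6 epimers) | O=C1C(C)CC[C@@]2(CCCC(C)=C)OC[C@H](C(C)C)N12 | intermediate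
8 | 2,2-dimethylbutane-1,4-diol | OCCC(C)(C)CO | starting material
9 | 1,4-diiodo-2,2-dimethylbutane | ICCC(C)(C)CI | intermediate
10 | (3S,6S,8aR)-6-(4-iodo-3,3-dimethylbutyl)-6-methyl derivative of 6 | O=C1[C@@](C)(CCC(C)(C)CI)CC[C@@]2(CCCC(C)=C)OC[C@H](C(C)C)N12 | intermediate
11 | tricyclic hemiaminal from ring closure onto the lactam carbonyl (lithium alkoxide in the flask) | OC12CC(C)(C)CC[C@@]1(C)CC[C@@]1(CCCC(C)=C)OC[C@H](C(C)C)N21 | intermediate
12 | (S)-2,5,5-trimethyl-2-(7-methyl-3-oxooct-7-en-1-yl)cyclohexan-1-one | O=C1CC(C)(C)CC[C@@]1(C)CCC(=O)CCCC(C)=C | intermediate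
13 | (4aS)-4a,7,7-trimethyl-1-(3-methylbut-3-en-1-yl)-4,4a,5,6,7,8-hexahydronaphthalen-2(3H)-one | O=C1CC[C@]2(C)CCC(C)(C)CC2=C1CCC(C)=C | intermediate
14 | (1S,4aS,8aS)-4a,7,7-trimethyl-1-(3-methylbut-3-en-1-yl)octahydronaphthalen-2(1H)-one | O=C1CC[C@]2(C)CCC(C)(C)C[C@H]2[C@@H]1CCC(C)=C | intermediate
15 | (1S,4aS,8aS)-4a,7,7-trimethyl-1-(3-methylbut-3-en-1-yl)-4a,5,6,7,8,8a-hexahydronaphthalen-2(1H)-one | O=C1C=C[C@]2(C)CCC(C)(C)C[C@H]2[C@@H]1CCC(C)=C | intermediate
16 | (1S,4aS,8aS)-2,4a,7,7-tetramethyl-1-(3-methylbut-3-en-1-yl)-1,2,4a,5,6,7,8,8a-octahydronaphthalen-2-ol (carbinol epimers) | CC1(O)C=C[C@]2(C)CCC(C)(C)C[C@H]2[C@@H]1CCC(C)=C | intermediate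
17 | (4S,4aS,8aR)-3,6,6,8a-tetramethyl-4-(3-methylbut-3-en-1-yl)-4a,5,6,7,8,8a-hexahydronaphthalen-1(4H)-one | CC1=CC(=O)[C@]2(C)CCC(C)(C)C[C@H]2[C@@H]1CCC(C)=C | intermediate
18 | (1R,4S,4aS,8aR)-3,6,6,8a-tetramethyl-4-(3-methylbut-3-en-1-yl)-1,4,4a,5,6,7,8,8a-octahydronaphthalen-1-ol | CC1=C[C@@H](O)[C@]2(C)CCC(C)(C)C[C@H]2[C@@H]1CCC(C)=C | intermediate
19 | but-2-yn-1-yl ether of 18 | CC1=C[C@@H](OCC#CC)[C@]2(C)CCC(C)(C)C[C@H]2[C@@H]1CCC(C)=C | intermediate
20 | 1-[(1S,2S,4aS,8aS)-2,4a,7,7-tetramethyl-1-(3-methylbut-3-en-1-yl)-1,2,4a,5,6,7,8,8a-octahydronaphthalen-2-yl]but-2-yn-1-ol (carbinol epimers) | CC#CC(O)[C@@]1(C)C=C[C@]2(C)CCC(C)(C)C[C@H]2[C@@H]1CCC(C)=C | intermediate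
21 | ynone from 20 | CC#CC(=O)[C@@]1(C)C=C[C@]2(C)CCC(C)(C)C[C@H]2[C@@H]1CCC(C)=C | intermediate
22 | (1S)-carbinol epimer of 20 | CC#C[C@@H](O)[C@@]1(C)C=C[C@]2(C)CCC(C)(C)C[C@H]2[C@@H]1CCC(C)=C | intermediate
23 | tert-butyldimethylsilyl ether of 22 | CC#C[C@@H](O[Si](C)(C)C(C)(C)C)[C@@]1(C)C=C[C@]2(C)CCC(C)(C)C[C@H]2[C@@H]1CCC(C)=C | intermediate
24 | 2,2-dibromo-1-methylcyclopropyl derivative of 23 (cyclopropane epimers) | CC#C[C@@H](O[Si](C)(C)C(C)(C)C)[C@@]1(C)C=C[C@]2(C)CCC(C)(C)C[C@H]2[C@@H]1CCC1(C)CC1(Br)Br | intermediate
25 | allenyne with the side chain 3-methylpenta-3,4-dien-1-yl | CC#C[C@@H](O[Si](C)(C)C(C)(C)C)[C@@]1(C)C=C[C@]2(C)CCC(C)(C)C[C@H]2[C@@H]1CCC(C)=C=C | intermediate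
26 | tetracyclic dienone (ring-A 2-methylcyclopentenone, tetrasubstituted ring-B alkene, ring-B silyl ether, ring-C alkene) | C/C1=C2\CC(=O)C(C)=C2[C@@H](O[Si](C)(C)C(C)(C)C)[C@@]2(C)C=C[C@]3(C)CCC(C)(C)C[C@H]3[C@@H]2CC1 | intermediate
27 | ring-A (R)-allylic alcohol of 26 | C/C1=C2\C[C@@H](O)C(C)=C2[C@@H](O[Si](C)(C)C(C)(C)C)[C@@]2(C)C=C[C@]3(C)CCC(C)(C)C[C@H]3[C@@H]2CC1 | intermediate
28 | dienediol (desilylated 27) | C/C1=C2\C[C@@H](O)C(C)=C2[C@@H](O)[C@@]2(C)C=C[C@]3(C)CCC(C)(C)C[C@H]3[C@@H]2CC1 | intermediate
29 | target diol CNP0213887.1 | C/C1=C2\C[C@@H](O)[C@H](C)[C@@H]2[C@@H](O)[C@@]2(C)CC[C@]3(C)CCC(C)(C)C[C@H]3[C@@H]2CC1 | target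

**Step count and risks**

Total step count: 22. Longest linear sequence: 21 steps (steps 1–3 and 5–22; step 4 is a one-step branch).

Steps most likely to fail:

Step 5. The t-BuLi may add to the lactam carbonyl, or the alkyllithium may be protonated, before the ring closes; incomplete facial selectivity in the alkylation would lower the enantiomeric purity. The fallback uses known chemistry, sets out from bromide 1 and rejoins at diketone 12, buying ring D instead of making it. The Grignard reagent 3 from 1 is added to acrolein to give 7-methylocta-1,7-dien-3-ol F1, which MnO2 oxidises to 7-methylocta-1,7-dien-3-one F2. Commercial 3,3-dimethylcyclohexanone is methylated at its unhindered α-CH2 (LiN(i-Pr)2, MeI) to 2,5,5-trimethylcyclohexan-1-one F3 and condensed with (R)-1-phenylethylamine to the imine F4. The chiral-imine (deracemizing) Michael addition of F4 to F2 through the more substituted secondary enamine, followed by aqueous acetic acid, should give 12.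

Step 19. The eight-membered ring may fail to close, with cycloisomerization or oligomerization of the allene or reaction at the proximal allene bond taking over. The fallback sets out from alcohol 22 and rejoins at dienone 26, making ring A first and ring B second. Alcohol 22 is silylated with chloro(dimethyl)vinylsilane to the dimethyl(vinyl)silyl ether F5. A Co2(CO)8-mediated Pauson–Khand reaction through this temporary silicon tether (only a five-membered siloxane has to form), with protodesilylation in wet acetonitrile, gives the ring-A cyclopentenone alcohol F6. TBSOTf gives its silyl ether F7, and OsO4 (cat.)/NaIO4 cleaves the 1,1-disubstituted alkene to the methyl ketone F8. Base-mediated intramolecular vinylogous aldol condensation (KOt-Bu, t-BuOH) between the γ-CH2 of the cyclopentenone and the methyl ketone then closes ring B to the conjugated dienone 26.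

Step 22. Hydrogen may add 1,4 across the conjugated diene, the ring-B alkene may be reduced as well, or the tetrasubstituted ring-A alkene may not react. The fallback sets out from dienone 26 and rejoins at target 29, hydrogenating at the ketone oxidation level. Bu4NF gives the hydroxy dienone F9. Directed hydrogenation with [Ir(cod)(PCy3)(py)]PF6, guided by the allylic ring-B hydroxyl, reduces the enone C=C (after which the ring-B alkene is isolated) and the ring-C alkene to give hydroxy ketone F10. NaBH4 attacks the less hindered face to give the epimeric diol F11. Mitsunobu inversion at the unhindered ring-A carbinol with 4-nitrobenzoic acid gives the 4-nitrobenzoate F12, and K2CO3/MeOH releases 29.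

**Further compounds**

F1 | step 5 | 7-methylocta-1,7-dien-3-ol | C=CC(O)CCCC(C)=C
F2 | step 5 | 7-methylocta-1,7-dien-3-one | C=CC(=O)CCCC(C)=C
F3 | step 5 | 2,5,5-trimethylcyclohexan-1-one | CC1CCC(C)(C)CC1=O
F4 | step 5 | (R)-1-phenylethylamine imine of F3 | CC1CCC(C)(C)CC1=N[C@H](C)c1ccccc1
F5 | step 19 | dimethyl(vinyl)silyl ether of 22 | CC#C[C@@H](O[Si](C)(C)C=C)[C@@]1(C)C=C[C@]2(C)CCC(C)(C)C[C@H]2[C@@H]1CCC(C)=C
F6 | step 19 | ring-A cyclopentenone alcohol | O=C1CCC(=C1C)[C@@H](O)[C@@]1(C)C=C[C@]2(C)CCC(C)(C)C[C@H]2[C@@H]1CCC(C)=C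
F7 | step 19 | tert-butyldimethylsilyl ether of F6 | O=C1CCC(=C1C)[C@@H](O[Si](C)(C)C(C)(C)C)[C@@]1(C)C=C[C@]2(C)CCC(C)(C)C[C@H]2[C@@H]1CCC(C)=C
F8 | step 19 | methyl ketone from F7 | O=C1CCC(=C1C)[C@@H](O[Si](C)(C)C(C)(C)C)[C@@]1(C)C=C[C@]2(C)CCC(C)(C)C[C@H]2[C@@H]1CCC(C)=O
F9 | step 22 | hydroxy dienone (desilylated 26) | C/C1=C2\CC(=O)C(C)=C2[C@@H](O)[C@@]2(C)C=C[C@]3(C)CCC(C)(C)C[C@H]3[C@@H]2CC1
F10 | step 22 | hydroxy ketone with saturated rings A and C | C/C1=C2\CC(=O)[C@H](C)[C@@H]2[C@@H](O)[C@@]2(C)CC[C@]3(C)CCC(C)(C)C[C@H]3[C@@H]2CC1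
F11 | step 22 | ring-A carbinol epimer of 29 | C/C1=C2\C[C@H](O)[C@H](C)[C@@H]2[C@@H](O)[C@@]2(C)CC[C@]3(C)CCC(C)(C)C[C@H]3[C@@H]2CC1
F12 | step 22 | ring-A 4-nitrobenzoate of 29 | C/C1=C2\C[C@@H](OC(=O)c3ccc(cc3)[N+](=O)[O-])[C@H](C)[C@@H]2[C@@H](O)[C@@]2(C)CC[C@]3(C)CCC(C)(C)C[C@H]3[C@@H]2CC1
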